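**Plan**
- Retrosynthetic cuts, last-made first: C4a–C5 and C8a–C8 of naphthalene A (aryne + furan); the two furan–aryl bonds that end as C8–C5(isoquinoline A) and C6–C6'(naphthalene B); the C1'–C5 biaryl bond of the naphthalene B/isoquinoline B half; C1–C8a of each isoquinoline.
- Feature used: the C5–C8 ring of naphthalene A carries OH on C5, naphthalene B on C6 and isoquinoline A on C8. This is the oxygen and the 2,4-diaryl pattern of a furan laid across the aryne carbons C4a/C8a.
- Forward: the isoquinoline ring closes by Bischler–Napieralski cyclisation and naphthalene B by Stobbe condensation and ring closure. Suzuki couplings join isoquinoline B to naphthalene B and attach both halves to 2,4-dibromofuran. The aryne [4+2] closes the last ring of naphthalene A, and acid opens the oxygen bridge to the C5 naphthol.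
- The aryne carries a pinacolboryl group where the C4 methoxy group will stand. Boron polarises the aryne so that the free furan α-carbon bonds next to it, which a methoxy group would not do. It is oxidised and methylated after the cycloaddition.
- Stereochemistry: C3 of both isoquinolines comes from a D-alaninol-derived cyclic sulfamidate (chiral pool); C1 is set by 1,3-trans-selective hydride reduction of the cyclic imine. Three benzyl ethers and two Cbz groups fall in the last step.

Key step: step 24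

Assumption: the structure defines the four stereocentres (1R,3R in both tetrahydroisoquinolines) but not the sense of the hindered biaryl axes. The route fixes the centres and carries the rotamers about the C5–C1' axis (formed in step 15) as they form; they can be separated by chromatography if one is wanted.

Shorthand in names: IQ = (1R,3R)-8-(benzyloxy)-2-[(benzyloxy)carbonyl]-1,3-dimethyl-1,2,3,4-tetrahydroisoquinolin-5-yl; Bpin = 4,4,5,5-tetramethyl-1,3,2-dioxaborolan-2-yl; NB = 5-(benzyloxy)-1-IQ-4-methoxy-2-methylnaphthalen-6-yl. Primed locants belong to naphthalene B.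

**Isoquinoline building block**

Step 1
Reactants: 1 4-bromo-3-iodophenol
Product: 2 4-(benzyloxy)-1-bromo-2-iodobenzene
Conditions: BnBr, K2CO3, DMF, rt
Reagents that add atoms: benzyl bromide, BrCc1ccccc1
Why: Williamson etherification of the phenoxide gives a benzyl ether that should survive all later steps and fall in the final hydrogenolysis.

Step 2
Reactants: 2 4-(benzyloxy)-1-bromo-2-iodobenzene; 3 tert-butyl (4R)-4-methyl-1,2,3-oxathiazolidine-3-carboxylate 2,2-dioxide
Product: 6 tert-butyl N-[(2R)-1-[5-(benzyloxy)-2-bromophenyl]propan-2-yl]carbamate, via aryl Grignard reagent 4 (not isolated), via N-sulfamate magnesium salt 5 (not isolated)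
Conditions: iPrMgCl·LiCl, THF, −30 °C; CuI (10 mol%), 3, −30 → 0 °C; aq. citric acid, rt
Reagents that add atoms: none
Why: iodine–magnesium exchange takes the iodide and spares the bromide, and the copper-catalysed SN2 opening of the cyclic sulfamidate at its CH2–O carbon leaves the (R)-centre untouched, so C3 is taken from D-alaninol before mild acid hydrolyses the N-sulfate.

Step 3
Reactants: 6 tert-butyl N-[(2R)-1-[5-(benzyloxy)-2-bromophenyl]propan-2-yl]carbamate
Product: 8 N-[(2R)-1-[5-(benzyloxy)-2-bromophenyl]propan-2-yl]acetamide, via amine hydrochloride 7 (not isolated)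
Conditions: 4 M HCl in dioxane, rt; then Ac2O, Et3N, CH2Cl2, 0 °C → rt
Reagents that add atoms: acetic anhydride, CC(=O)OC(C)=O
Why: acidolysis of the Boc group followed by N-acetylation supplies the amide whose acetyl carbon becomes C1 and whose methyl group becomes the C1 methyl.

Step 4
Reactants: 8 N-[(2R)-1-[5-(benzyloxy)-2-bromophenyl]propan-2-yl]acetamide
Product: 9 (3R)-8-(benzyloxy)-5-bromo-1,3-dimethyl-3,4-dihydroisoquinoline
Conditions: Tf2O, 2-chloropyridine, CH2Cl2, −78 → 40 °C
Reagents that add atoms: none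
Why: Bischler–Napieralski cyclisation of the triflic anhydride-activated amide can only close at the one free ortho carbon, next to the benzyloxy group, because bromine blocks the other, which gives the 8-oxygenated ring and keeps the bromide as the later coupling handle.

Step 5
Reactants: 9 (3R)-8-(benzyloxy)-5-bromo-1,3-dimethyl-3,4-dihydroisoquinoline
Product: 10 (1R,3R)-8-(benzyloxy)-5-bromo-1,3-dimethyl-1,2,3,4-tetrahydroisoquinoline
Conditions: LiAlH4, AlMe3, THF, −78 → −20 °C
Reagents that add atoms: none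
Why: AlMe3 on nitrogen pushes the C3 methyl group pseudo-axial and hydride then adds axially to C1, the known 1,3-trans-selective reduction of 1,3-dimethyl-3,4-dihydroisoquinolines, so C1 should be set R under control of C3 (any cis isomer removed by chromatography).

Step 6
Reactants: 10 (1R,3R)-8-(benzyloxy)-5-bromo-1,3-dimethyl-1,2,3,4-tetrahydroisoquinoline
Product: 11 benzyl (1R,3R)-8-(benzyloxy)-5-bromo-1,3-dimethyl-3,4-dihydro-1H-isoquinoline-2-carboxylate (IQ–Br)
Conditions: CbzCl, Na2CO3, CH2Cl2/H2O, 0 °C → rt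
Reagents that add atoms: benzyl chloroformate, O=C(Cl)OCc1ccccc1
Why: Schotten–Baumann carbamate formation masks the basic nitrogen against palladium binding, oxidation and N-methylation, and the Cbz group leaves with the benzyl ethers at the end.

Step 7
Reactants: 11 IQ–Br
Product: 12 benzyl (1R,3R)-8-(benzyloxy)-1,3-dimethyl-5-Bpin-3,4-dihydro-1H-isoquinoline-2-carboxylate (IQ–Bpin)
Conditions: B2pin2, PdCl2(dppf), KOAc, dioxane, 90 °C
Reagents that add atoms: bis(pinacolato)diboron, CC1(C)OB(OC1(C)C)B1OC(C)(C)C(C)(C)O1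
Why: Miyaura borylation of the aryl bromide under zerovalent palladium catalysis tolerates the carbamate and the benzyl ether.

**Naphthalene B and its union with isoquinoline B**

Step 8
Reactants: 13 5-(benzyloxy)-2-bromobenzaldehyde; 14 diethyl succinate
Product: 15 (3E)-4-[5-(benzyloxy)-2-bromophenyl]-3-(ethoxycarbonyl)but-3-enoic acid
Conditions: KOtBu, tBuOH, reflux; then aq. HCl
Reagents that add atoms: none
Why: Stobbe condensation gives, through its lactone intermediate, the half-ester with the aryl group cis to the CH2CO2H arm as needed for ring closure.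

Step 9
Reactants: 15 (3E)-4-[5-(benzyloxy)-2-bromophenyl]-3-(ethoxycarbonyl)but-3-enoic acid
Product: 16 ethyl 4-acetoxy-5-(benzyloxy)-8-bromonaphthalene-2-carboxylate
Conditions: Ac2O, NaOAc, reflux
Reagents that add atoms: acetic anhydride, CC(=O)OC(C)=O
Why: intramolecular Friedel–Crafts acylation through the mixed anhydride, enolisation and O-acetylation build the naphthalene, and the bromine forces closure at the carbon next to the benzyloxy group so that the two peri oxygens are in place.

Step 10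
Reactants: 16 ethyl 4-acetoxy-5-(benzyloxy)-8-bromonaphthalene-2-carboxylate
Product: 18 ethyl 5-(benzyloxy)-8-bromo-4-methoxynaphthalene-2-carboxylate, via C4 naphthol 17 (not isolated)
Conditions: K2CO3, EtOH, 40 °C; then MeI, DMF, rt
Reagents that add atoms: iodomethane, CI
Why: ethanolysis of the aryl acetate frees only the C4 oxygen, which is methylated as its phenoxide while O5 stays benzylated, so the two peri oxygens are told apart.

Step 11
Reactants: 18 ethyl 5-(benzyloxy)-8-bromo-4-methoxynaphthalene-2-carboxylate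
Product: 19 [5-(benzyloxy)-8-bromo-4-methoxynaphthalen-2-yl]methanol
Conditions: LiAlH4, THF, 0 °C
Reagents that add atoms: none
Why: hydride reduction of the ester to the primary alcohol leaves the aryl bromide alone at 0 °C.

Step 12
Reactants: 19 [5-(benzyloxy)-8-bromo-4-methoxynaphthalen-2-yl]methanol
Product: 20 8-methoxy-6-methylnaphthalen-1-ol
Conditions: H2 (4 bar), 10% Pd/C, EtOH/AcOH, 40 °C
Reagents that add atoms: none
Why: one catalytic hydrogenolysis should remove the blocking bromine, the benzyl ether and the benzylic hydroxyl (helped by the HBr set free), turning the carbinol into the C2' methyl group.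

Step 13
Reactants: 20 8-methoxy-6-methylnaphthalen-1-ol
Product: 21 8-methoxy-6-methylnaphthalen-1-yl acetate
Conditions: Ac2O, pyridine, CH2Cl2, rt
Reagents that add atoms: acetic anhydride, CC(=O)OC(C)=O
Why: O-acetylation deactivates the naphthol ring so that the next bromination goes to the methoxy-bearing ring.

Step 14
Reactants: 21 8-methoxy-6-methylnaphthalen-1-yl acetate
Product: 22 5-bromo-8-methoxy-6-methylnaphthalen-1-yl acetate
Conditions: NBS, MeCN, 0 °C
Reagents that add atoms: N-bromosuccinimide, O=C1CCC(=O)N1Br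
Why: electrophilic bromination should go para to the methoxy group, at the α-carbon next to the methyl group (C1'), the most activated position once the other ring carries an acetate.

Step 15
Reactants: 22 5-bromo-8-methoxy-6-methylnaphthalen-1-yl acetate; 12 IQ–Bpin
Product: 24 1-IQ-4-methoxy-2-methylnaphthalen-5-ol (5-IQ-8-methoxy-6-methylnaphthalen-1-ol), via biaryl acetate 23 (not isolated)
Conditions: Pd2(dba)3, SPhos, K3PO4, toluene/H2O, 100 °C; then K2CO3, MeOH, rt
Reagents that add atoms: none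
Why: Suzuki–Miyaura coupling with a dialkylbiarylphosphine ligand suited to ortho-substituted partners builds the C5–C1' axis and methanolysis frees the C5' naphthol (acetate lost during the coupling leads to the same product), the stereocentres being untouched.

Step 16
Reactants: 24 1-IQ-4-methoxy-2-methylnaphthalen-5-ol
Product: 25 6-bromo-1-IQ-4-methoxy-2-methylnaphthalen-5-ol
Conditions: NBS, iPr2NH (10 mol%), CH2Cl2, −20 °C
Reagents that add atoms: N-bromosuccinimide, O=C1CCC(=O)N1Br
Why: amine-mediated NBS bromination of a free naphthol goes ortho (C6'), the para carbon C8' being shielded by the peri isoquinoline and the benzylated isoquinoline ring being far less activated.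

Step 17
Reactants: 25 6-bromo-1-IQ-4-methoxy-2-methylnaphthalen-5-ol
Product: 26 5-(benzyloxy)-6-bromo-1-IQ-4-methoxy-2-methylnaphthalene (NB–Br)
Conditions: BnBr, K2CO3, DMF, rt
Reagents that add atoms: benzyl bromide, BrCc1ccccc1
Why: Williamson etherification protects the naphthol against the Grignard reagent and the aryne of the key step.

Step 18
Reactants: 26 NB–Br
Product: 27 5-(benzyloxy)-1-IQ-4-methoxy-2-methyl-6-Bpin-naphthalene (NB–Bpin)
Conditions: B2pin2, PdCl2(dppf), KOAc, dioxane, 90 °C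
Reagents that add atoms: bis(pinacolato)diboron, CC1(C)OB(OC1(C)C)B1OC(C)(C)C(C)(C)O1
Why: Miyaura borylation converts the ortho-alkoxy aryl bromide into the boronate for the furan coupling.

**Furan assembly**

Step 19
Reactants: 28 2,4-dibromofuran; 12 IQ–Bpin
Product: 29 4-bromo-2-IQ-furan
Conditions: Pd(PPh3)4, Na2CO3, DME/H2O, 70 °C (28 in slight excess)
Reagents that add atoms: none
Why: in this Suzuki coupling zerovalent palladium inserts into the C–Br bond next to the furan oxygen (C2) ahead of the one at C4, the known site selectivity of 2,4-dibromofuran.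

Step 20
Reactants: 29 4-bromo-2-IQ-furan; 27 NB–Bpin
Product: 30 2-IQ-4-NB-furan
Conditions: Pd2(dba)3, SPhos, K3PO4, dioxane/H2O, 90 °C
Reagents that add atoms: none
Why: Suzuki coupling at the remaining furan C4 bromide makes a furan–aryl bond that is far less hindered than the biaryl bond it becomes.

**Aryne precursor**

Step 21
Reactants: 31 4-methylphenol
Product: 32 2,6-diiodo-4-methylphenol
Conditions: NIS (2.1 equiv), TsOH (cat.), MeCN, rt
Reagents that add atoms: N-iodosuccinimide, O=C1CCC(=O)N1I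
Why: electrophilic iodination takes both ortho positions because the para position is blocked by the methyl group.

Step 22
Reactants: 32 2,6-diiodo-4-methylphenol
Product: 34 2-iodo-4-methyl-6-Bpin-phenol, via magnesiated phenoxide 33 (not isolated)
Conditions: MeMgCl then iPrMgCl, LiCl, THF, −30 → 0 °C; iPrOBpin, −30 °C → rt; aq. NH4Cl
Reagents that add atoms: 2-isopropoxy-4,4,5,5-tetramethyl-1,3,2-dioxaborolane, CC(C)OB1OC(C)(C)C(C)(C)O1
Why: after deprotonation of the phenol one iodine–magnesium exchange gives an aryl Grignard whose charge should hold back a second exchange, and the borate ester traps it.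

Step 23
Reactants: 34 2-iodo-4-methyl-6-Bpin-phenol
Product: 35 2-iodo-4-methyl-6-Bpin-phenyl trifluoromethanesulfonate
Conditions: Tf2O, pyridine, CH2Cl2, 0 °C
Reagents that add atoms: trifluoromethanesulfonic anhydride, O=S(=O)(OS(=O)(=O)C(F)(F)F)C(F)(F)F
Why: O-triflation gives the ortho-iodoaryl triflate, the known type of precursor from which 3-borylbenzynes are released by a Grignard reagent.

**Key step and end game**

Step 24
Reactants: 35 2-iodo-4-methyl-6-Bpin-phenyl trifluoromethanesulfonate; 30 2-IQ-4-NB-furan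
Product: 38 8-IQ-6-NB-2-methyl-4-Bpin-5,8-dihydro-5,8-epoxynaphthalene (naphthalene A numbering; both bridgehead epimers), via aryl Grignard reagent 36 (not isolated), via 3-boryl-5-methylbenzyne 37 (not isolated)
Conditions: 35 (3 equiv), iPrMgCl·LiCl (slow addition), THF, −78 °C → rt
Reagents that add atoms: none
Why: Iodine–magnesium exchange at −78 °C gives 36, which loses magnesium triflate to form aryne 37; this adds across furan C2 and C5 of 30 in a concerted, asynchronous [4+2] cycloaddition, the known behaviour of 3-borylbenzynes towards 2-substituted furans. The six-membered ring C4a–C5–C6–C7–C8–C8a closes in this one intermolecular cycloaddition, which forms C4a–C5 and C8a–C8 together and leaves the furan oxygen as a bridge between C5 and C8. The bridgehead centres C5 and C8 arise without control relative to the distant isoquinoline centres, which does not matter because both become sp2 carbons in step 27. The selectivity needed is regiochemical: the furan carbon bearing isoquinoline A must bond to the aryne carbon remote from boron. The σ-donating pinacolboryl group makes the aryne carbon next to it the electrophilic one, so the more nucleophilic, unsubstituted furan α-carbon bonds there, and its bulk keeps the aryl-bearing furan carbon on the far side; a methoxy group at this position would polarise the aryne in the opposite sense. Exchange at iodine should outrun attack of the Grignard reagent on the boronate and the carbamates at −78 °C, and the benzyl ethers are inert.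

Step 25
Reactants: 38 8-IQ-6-NB-2-methyl-4-Bpin-5,8-dihydro-5,8-epoxynaphthalene
Product: 39 8-IQ-6-NB-2-methyl-5,8-dihydro-5,8-epoxynaphthalen-4-ol
Conditions: NaBO3·4H2O, THF/H2O, rt
Reagents that add atoms: sodium perborate, [Na+].[O-]OB=O
Why: oxidation of the aryl boronate by 1,2-shift of the aryl group from boron to oxygen puts the C4 oxygen in place under conditions that carbamates, ethers and the bridged alkene tolerate.

Step 26
Reactants: 39 8-IQ-6-NB-2-methyl-5,8-dihydro-5,8-epoxynaphthalen-4-ol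
Product: 40 8-IQ-6-NB-4-methoxy-2-methyl-5,8-dihydro-5,8-epoxynaphthalene
Conditions: MeI, K2CO3, DMF, rt
Reagents that add atoms: iodomethane, CI
Why: Williamson methylation of the only free phenol is done before the bridge is opened, so the C4 and C5 oxygens never have to be told apart, and the carbamate nitrogens cannot be quaternised.

Step 27
Reactants: 40 8-IQ-6-NB-4-methoxy-2-methyl-5,8-dihydro-5,8-epoxynaphthalene
Product: 41 8-IQ-6-NB-4-methoxy-2-methylnaphthalen-5-ol
Conditions: TFA, CH2Cl2, 0 °C → rt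
Reagents that add atoms: none
Why: in this acid-catalysed isomerisation of a 1,4-epoxy-1,4-dihydronaphthalene to a 1-naphthol the C8–O bond should ionise because its cation is tertiary, benzylic to two arenes and allylic towards C6, after which a 1,2-hydride shift from C5 to C6 gives the C5 ketone whose enol is the naphthol.

Step 28
Reactants: 41 8-IQ-6-NB-4-methoxy-2-methylnaphthalen-5-ol
Product: 42 8-[(1R,3R)-8-hydroxy-1,3-dimethyl-1,2,3,4-tetrahydroisoquinolin-5-yl]-6-{5-hydroxy-1-[(1R,3R)-8-hydroxy-1,3-dimethyl-1,2,3,4-tetrahydroisoquinolin-5-yl]-4-methoxy-2-methylnaphthalen-6-yl}-4-methoxy-2-methylnaphthalen-5-ol (CNP0077060.1)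
Conditions: H2 (1 atm), 10% Pd/C, MeOH/THF, rt
Reagents that add atoms: none
Why: hydrogenolysis cleaves the three benzyl ethers and the two benzyl carbamates (with loss of CO2) without touching a stereocentre or the naphthalene rings.

**Compound list**

1 | 4-bromo-3-iodophenol | Oc1ccc(Br)c(I)c1 | starting material
2 | 4-(benzyloxy)-1-bromo-2-iodobenzene | Brc1ccc(OCc2ccccc2)cc1I | intermediate
3 | tert-butyl (4R)-4-methyl-1,2,3-oxathiazolidine-3-carboxylate 2,2-dioxide | C[C@@H]1COS(=O)(=O)N1C(=O)OC(C)(C)C | starting material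
4 | [5-(benzyloxy)-2-bromophenyl]magnesium chloride | Cl[Mg]c1cc(OCc2ccccc2)ccc1Br | intermediate
5 | chloromagnesium N-[(2R)-1-[5-(benzyloxy)-2-bromophenyl]propan-2-yl]-N-(tert-butoxycarbonyl)sulfamate | C[C@H](Cc1cc(OCc2ccccc2)ccc1Br)N(C(=O)OC(C)(C)C)S(=O)(=O)O[Mg]Cl | intermediate
6 | tert-butyl N-[(2R)-1-[5-(benzyloxy)-2-bromophenyl]propan-2-yl]carbamate | C[C@H](Cc1cc(OCc2ccccc2)ccc1Br)NC(=O)OC(C)(C)C | intermediate
7 | (2R)-1-[5-(benzyloxy)-2-bromophenyl]propan-2-aminium chloride | C[C@H](Cc1cc(OCc2ccccc2)ccc1Br)[NH3+].[Cl-] | intermediate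
8 | N-[(2R)-1-[5-(benzyloxy)-2-bromophenyl]propan-2-yl]acetamide | C[C@H](Cc1cc(OCc2ccccc2)ccc1Br)NC(C)=O | intermediate
9 | (3R)-8-(benzyloxy)-5-bromo-1,3-dimethyl-3,4-dihydroisoquinoline | Brc1ccc(OCc2ccccc2)c2c1C[C@@H](C)N=C2C | intermediate
10 | (1R,3R)-8-(benzyloxy)-5-bromo-1,3-dimethyl-1,2,3,4-tetrahydroisoquinoline | Brc1ccc(OCc2ccccc2)c2c1C[C@@H](C)N[C@@H]2C | intermediate
11 | benzyl (1R,3R)-8-(benzyloxy)-5-bromo-1,3-dimethyl-3,4-dihydro-1H-isoquinoline-2-carboxylate (IQ–Br) | Brc1ccc(OCc2ccccc2)c2c1C[C@@H](C)N(C(=O)OCc1ccccc1)[C@@H]2C | intermediate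
12 | benzyl (1R,3R)-8-(benzyloxy)-1,3-dimethyl-5-Bpin-3,4-dihydro-1H-isoquinoline-2-carboxylate (IQ–Bpin) | CC1(C)OB(c2ccc(OCc3ccccc3)c3c2C[C@@H](C)N(C(=O)OCc2ccccc2)[C@@H]3C)OC1(C)C | intermediate
13 | 5-(benzyloxy)-2-bromobenzaldehyde | O=Cc1cc(OCc2ccccc2)ccc1Br | starting material
14 | diethyl succinate | CCOC(=O)CCC(=O)OCC | starting material
15 | (3E)-4-[5-(benzyloxy)-2-bromophenyl]-3-(ethoxycarbonyl)but-3-enoic acid | CCOC(=O)/C(CC(=O)O)=C/c1cc(OCc2ccccc2)ccc1Br | intermediate
16 | ethyl 4-acetoxy-5-(benzyloxy)-8-bromonaphthalene-2-carboxylate | CCOC(=O)c1cc(OC(C)=O)c2c(OCc3ccccc3)ccc(Br)c2c1 | intermediate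
17 | ethyl 5-(benzyloxy)-8-bromo-4-hydroxynaphthalene-2-carboxylate | CCOC(=O)c1cc(O)c2c(OCc3ccccc3)ccc(Br)c2c1 | intermediate
18 | ethyl 5-(benzyloxy)-8-bromo-4-methoxynaphthalene-2-carboxylate | CCOC(=O)c1cc(OC)c2c(OCc3ccccc3)ccc(Br)c2c1 | intermediate
19 | [5-(benzyloxy)-8-bromo-4-methoxynaphthalen-2-yl]methanol | OCc1cc(OC)c2c(OCc3ccccc3)ccc(Br)c2c1 | intermediate
20 | 8-methoxy-6-methylnaphthalen-1-ol | COc1cc(C)cc2cccc(O)c12 | intermediate
21 | 8-methoxy-6-methylnaphthalen-1-yl acetate | COc1cc(C)cc2cccc(OC(C)=O)c12 | intermediate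
22 | 5-bromo-8-methoxy-6-methylnaphthalen-1-yl acetate | COc1cc(C)c(Br)c2cccc(OC(C)=O)c12 | intermediate
23 | 1-IQ-4-methoxy-2-methylnaphthalen-5-yl acetate | COc1cc(C)c(-c2ccc(OCc3ccccc3)c3c2C[C@@H](C)N(C(=O)OCc2ccccc2)[C@@H]3C)c2cccc(OC(C)=O)c12 | intermediate
24 | 1-IQ-4-methoxy-2-methylnaphthalen-5-ol | COc1cc(C)c(-c2ccc(OCc3ccccc3)c3c2C[C@@H](C)N(C(=O)OCc2ccccc2)[C@@H]3C)c2cccc(O)c12 | intermediate
25 | 6-bromo-1-IQ-4-methoxy-2-methylnaphthalen-5-ol | COc1cc(C)c(-c2ccc(OCc3ccccc3)c3c2C[C@@H](C)N(C(=O)OCc2ccccc2)[C@@H]3C)c2ccc(Br)c(O)c12 | intermediate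
26 | 5-(benzyloxy)-6-bromo-1-IQ-4-methoxy-2-methylnaphthalene (NB–Br) | COc1cc(C)c(-c2ccc(OCc3ccccc3)c3c2C[C@@H](C)N(C(=O)OCc2ccccc2)[C@@H]3C)c2ccc(Br)c(OCc3ccccc3)c12 | intermediate
27 | 5-(benzyloxy)-1-IQ-4-methoxy-2-methyl-6-Bpin-naphthalene (NB–Bpin) | COc1cc(C)c(-c2ccc(OCc3ccccc3)c3c2C[C@@H](C)N(C(=O)OCc2ccccc2)[C@@H]3C)c2ccc(B3OC(C)(C)C(C)(C)O3)c(OCc3ccccc3)c12 | intermediate
28 | 2,4-dibromofuran | Brc1coc(Br)c1 | starting material
29 | 4-bromo-2-IQ-furan | Brc1coc(-c2ccc(OCc3ccccc3)c3c2C[C@@H](C)N(C(=O)OCc2ccccc2)[C@@H]3C)c1 | intermediate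
30 | 2-IQ-4-NB-furan | c1c(-c2ccc3c(-c4ccc(OCc5ccccc5)c5c4C[C@@H](C)N(C(=O)OCc4ccccc4)[C@@H]5C)c(C)cc(OC)c3c2OCc2ccccc2)coc1-c1ccc(OCc2ccccc2)c2c1C[C@@H](C)N(C(=O)OCc1ccccc1)[C@@H]2C | intermediate
31 | 4-methylphenol | Cc1ccc(O)cc1 | starting material
32 | 2,6-diiodo-4-methylphenol | Cc1cc(I)c(O)c(I)c1 | intermediate
33 | chloromagnesium 2-(chloromagnesio)-6-iodo-4-methylphenoxide | Cc1cc(I)c(O[Mg]Cl)c([Mg]Cl)c1 | intermediate
34 | 2-iodo-4-methyl-6-Bpin-phenol | Cc1cc(I)c(O)c(B2OC(C)(C)C(C)(C)O2)c1 | intermediate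
35 | 2-iodo-4-methyl-6-Bpin-phenyl trifluoromethanesulfonate | Cc1cc(I)c(OS(=O)(=O)C(F)(F)F)c(B2OC(C)(C)C(C)(C)O2)c1 | intermediate
36 | [3-methyl-5-Bpin-6-(trifluoromethanesulfonyloxy)phenyl]magnesium chloride | Cc1cc([Mg]Cl)c(OS(=O)(=O)C(F)(F)F)c(B2OC(C)(C)C(C)(C)O2)c1 | intermediate
37 | 3-Bpin-5-methylbenzyne | CC1=CC#CC(B2OC(C)(C)C(C)(C)O2)=C1 | intermediate
38 | 8-IQ-6-NB-2-methyl-4-Bpin-5,8-dihydro-5,8-epoxynaphthalene (bridgeheads undefined, both epimers) | Cc1cc(B2OC(C)(C)C(C)(C)O2)c2c(c1)C1(c3ccc(OCc4ccccc4)c4c3C[C@@H](C)N(C(=O)OCc3ccccc3)[C@@H]4C)OC2C(c2ccc3c(-c4ccc(OCc5ccccc5)c5c4C[C@@H](C)N(C(=O)OCc4ccccc4)[C@@H]5C)c(C)cc(OC)c3c2OCc2ccccc2)=C1 | intermediate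
39 | 8-IQ-6-NB-2-methyl-5,8-dihydro-5,8-epoxynaphthalen-4-ol (both epimers) | Cc1cc(O)c2c(c1)C1(c3ccc(OCc4ccccc4)c4c3C[C@@H](C)N(C(=O)OCc3ccccc3)[C@@H]4C)OC2C(c2ccc3c(-c4ccc(OCc5ccccc5)c5c4C[C@@H](C)N(C(=O)OCc4ccccc4)[C@@H]5C)c(C)cc(OC)c3c2OCc2ccccc2)=C1 | intermediate
40 | 8-IQ-6-NB-4-methoxy-2-methyl-5,8-dihydro-5,8-epoxynaphthalene (both epimers) | Cc1cc(OC)c2c(c1)C1(c3ccc(OCc4ccccc4)c4c3C[C@@H](C)N(C(=O)OCc3ccccc3)[C@@H]4C)OC2C(c2ccc3c(-c4ccc(OCc5ccccc5)c5c4C[C@@H](C)N(C(=O)OCc4ccccc4)[C@@H]5C)c(C)cc(OC)c3c2OCc2ccccc2)=C1 | intermediate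
41 | 8-IQ-6-NB-4-methoxy-2-methylnaphthalen-5-ol | COc1cc(C)cc2c(-c3ccc(OCc4ccccc4)c4c3C[C@@H](C)N(C(=O)OCc3ccccc3)[C@@H]4C)cc(-c3ccc4c(-c5ccc(OCc6ccccc6)c6c5C[C@@H](C)N(C(=O)OCc5ccccc5)[C@@H]6C)c(C)cc(OC)c4c3OCc3ccccc3)c(O)c12 | intermediate
42 | CNP0077060.1 (name as in step 28) | COc1cc(C)cc2c(-c3ccc(O)c4c3C[C@@H](C)N[C@@H]4C)cc(-c3ccc4c(-c5ccc(O)c6c5C[C@@H](C)N[C@@H]6C)c(C)cc(OC)c4c3O)c(O)c12 | target

**Step count and risks**

Total: 28 steps. Longest linear sequence: 17 steps (13 → 42 through steps 8–18, 20, 24–28; the line from 1 is equally long).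

Steps most likely to fail:

1. Step 24. The aryne may be consumed by the Grignard reagent or by self-reaction faster than the hindered, precious furan captures it, or the two orientations of addition may not be separated well enough. The fallback gives up the ring construction and takes naphthalene A preformed; it sets out from naphthol 20 (with boronates 27 and 12) and comes back at target 42. Para-bromination of 20 (NBS, MeCN, −20 °C) should give 4-bromo-8-methoxy-6-methylnaphthalen-1-ol F1. Ortho-iodination (NIS, TsOH) gives 4-bromo-2-iodo-8-methoxy-6-methylnaphthalen-1-ol F2, and benzylation (BnBr, K2CO3) gives 1-(benzyloxy)-4-bromo-2-iodo-8-methoxy-6-methylnaphthalene F3. Suzuki coupling with 27 at the C–I bond (Pd(PPh3)4, Na2CO3, 60 °C) gives 5-(benzyloxy)-8-bromo-6-NB-4-methoxy-2-methylnaphthalene F4. A second coupling with 12 at C8 (Pd2(dba)3, SPhos, K3PO4) gives 5-(benzyloxy)-8-IQ-6-NB-4-methoxy-2-methylnaphthalene F5, and hydrogenolysis as in step 28 gives 42.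

2. Step 15. Protodeboronation of the ortho-substituted boronate 12 may outpace transmetalation at the crowded palladium centre of this doubly hindered axis. The fallback exchanges the roles of the partners; it sets out from bromide 22 (with bromide 11) and comes back at 24. Miyaura borylation of 22 (B2pin2, PdCl2(dppf), KOAc) gives 8-methoxy-6-methyl-5-Bpin-naphthalen-1-yl acetate F6. This is coupled with 11 (Pd2(dba)3, SPhos, K3PO4) so that the hindered isoquinoline is the electrophile, and methanolysis of the resulting acetate 23 gives 24.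

3. Step 12. The hydrogenolysis may stop after loss of bromine and benzyl and leave the benzylic C–O bond, or go on to saturate a ring. The fallback replaces C–O hydrogenolysis by hydride displacement; it sets out from alcohol 19 and comes back at 20. PBr3 gives 5-(benzyloxy)-8-bromo-2-(bromomethyl)-4-methoxynaphthalene F7, and LiAlH4 at 0 °C displaces the benzylic bromide to give 5-(benzyloxy)-8-bromo-4-methoxy-2-methylnaphthalene F8. Hydrogenolysis (H2, Pd/C, EtOH) then only has to remove the aryl bromine and the benzyl group to give 20.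

**Further compounds**

F1 | step 24 | 4-bromo-8-methoxy-6-methylnaphthalen-1-ol | COc1cc(C)cc2c(Br)ccc(O)c12
F2 | step 24 | 4-bromo-2-iodo-8-methoxy-6-methylnaphthalen-1-ol | COc1cc(C)cc2c(Br)cc(I)c(O)c12
F3 | step 24 | 1-(benzyloxy)-4-bromo-2-iodo-8-methoxy-6-methylnaphthalene | COc1cc(C)cc2c(Br)cc(I)c(OCc3ccccc3)c12
F4 | step 24 | 5-(benzyloxy)-8-bromo-6-NB-4-methoxy-2-methylnaphthalene | COc1cc(C)cc2c(Br)cc(-c3ccc4c(-c5ccc(OCc6ccccc6)c6c5C[C@@H](C)N(C(=O)OCc5ccccc5)[C@@H]6C)c(C)cc(OC)c4c3OCc3ccccc3)c(OCc3ccccc3)c12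
F5 | step 24 | 5-(benzyloxy)-8-IQ-6-NB-4-methoxy-2-methylnaphthalene | COc1cc(C)cc2c(-c3ccc(OCc4ccccc4)c4c3C[C@@H](C)N(C(=O)OCc3ccccc3)[C@@H]4C)cc(-c3ccc4c(-c5ccc(OCc6ccccc6)c6c5C[C@@H](C)N(C(=O)OCc5ccccc5)[C@@H]6C)c(C)cc(OC)c4c3OCc3ccccc3)c(OCc3ccccc3)c12
F6 | step 15 | 8-methoxy-6-methyl-5-Bpin-naphthalen-1-yl acetate | COc1cc(C)c(B2OC(C)(C)C(C)(C)O2)c2cccc(OC(C)=O)c12
F7 | step 12 | 5-(benzyloxy)-8-bromo-2-(bromomethyl)-4-methoxynaphthalene | BrCc1cc(OC)c2c(OCc3ccccc3)ccc(Br)c2c1
F8 | step 12 | 5-(benzyloxy)-8-bromo-4-methoxy-2-methylnaphthalene | Cc1cc(OC)c2c(OCc3ccccc3)ccc(Br)c2c1
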